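Ring C (O1, C2, C3, C4, C4a, C8a) is cut at O1–C2 and C2–C3. Removing the benzylic carbon C2 with ring B leaves a five-membered lactol, a 2-hydroxybenzofuran-3(2H)-one, the ring tautomer of the ring A ketoaldehyde. The key step puts C2 back as an enantiopure sulfonium benzylide: lactol opening, C2–C3 bond formation, epoxide closure and 6-endo attack of O1 expand the five-membered ring to ring C, join both halves and set C2 and C3 in one operation. It exploits the C3 carbinol/C4 ketone pair as a masked glyoxal and the lability of the C2–O bond next to para-oxygenated ring B. A symmetric phenol secures the 6-methyl pattern.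

Key step: step 12

Assumption: the benzylide from (2R,5R)-2,5-dimethylthiolane is taken to attack the ketoaldehyde with the same facial bias it shows towards simple aromatic aldehydes (S at the ylide-derived epoxide carbon). If the bias were reversed, the (2S,5S)-thiolane from (2R,5R)-hexane-2,5-diol would be used in the same way.

Step 1
Reactants: 1 2-methylresorcinol
Product: 2 1,3-bis(methoxymethoxy)-2-methylbenzene
Conditions: NaH (2.5 equiv), MOMCl (2.4 equiv), DMF, 0 → 23 °C
Reagents that add atoms: chloromethyl methyl ether (MOMCl), COCCl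
Why: Williamson-type O-alkylation of both phenoxides gives acetal ethers that withstand bases and organolithiums and come off together under mild acid at the end.

Step 2
Reactants: 2 1,3-bis(methoxymethoxy)-2-methylbenzene
Product: 4 3,5-bis(methoxymethoxy)-4-methylphenol, via aryl pinacol boronate 3 (not isolated)
Conditions: [Ir(OMe)(cod)]2 (1.5 mol %), 4,4'-di-tert-butyl-2,2'-bipyridine (3 mol %), B2pin2 (0.6 equiv), THF, 80 °C; then 30% aq H2O2, NaOH (cat.), 0 °C
Reagents that add atoms: hydrogen peroxide, OO; bis(pinacolato)diboron, CC1(C)OB(OC1(C)C)B1OC(C)(C)C(C)(C)O1 (boryl group of 3 only)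
Why: Sterically governed iridium-catalysed C–H borylation attacks only the one C–H without an ortho neighbour, and oxidation of the C–B bond gives a mirror-symmetric phenol whose free oxygen (the future O1) is already distinguished from the two protected ones, which settles 6-methyl against 8-methyl.

Step 3
Reactants: 4 3,5-bis(methoxymethoxy)-4-methylphenol
Product: 5 2-bromo-3,5-bis(methoxymethoxy)-4-methylphenol
Conditions: NBS (1.0 equiv), CH2Cl2, −78 → 0 °C
Reagents that add atoms: N-bromosuccinimide, O=C1CCC(=O)N1Br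
Why: In this electrophilic aromatic bromination the para position is blocked by methyl and the two ortho positions are equivalent, so one equivalent of NBS should give a single monobromide.

Step 4
Reactants: 5 2-bromo-3,5-bis(methoxymethoxy)-4-methylphenol
Product: 7 1-[6-hydroxy-2,4-bis(methoxymethoxy)-3-methylphenyl]ethan-1-one, via dilithiated phenolate 6 (not isolated)
Conditions: n-BuLi (2.2 equiv), THF, −78 °C; MeC(O)N(OMe)Me, −78 → 0 °C; H2O
Reagents that add atoms: N-methoxy-N-methylacetamide, CC(=O)N(C)OC; n-butyllithium, [Li]CCCC (lithium of 6 only)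
Why: After O-deprotonation and bromine–lithium exchange, the Weinreb ketone synthesis stops at the chelated tetrahedral adduct, so the aryl methyl ketone forms without over-addition and without any Lewis acid that would strip the MOM groups.

Step 5
Reactants: 7 1-[6-hydroxy-2,4-bis(methoxymethoxy)-3-methylphenyl]ethan-1-one
Product: 8 2-hydroxy-4,6-bis(methoxymethoxy)-5-methyl-1-benzofuran-3(2H)-one
Conditions: SeO2 (1.3 equiv), 1,4-dioxane/H2O, 80 °C
Reagents that add atoms: selenium dioxide, O=[Se]=O
Why: The Riley oxidation converts the acetyl CH3 into CHO, and the ortho phenol adds to the new aldehyde to give the five-membered lactol (configurationally labile at C2), which shields it from further oxidation.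

Step 6
Reactants: 9 4-hydroxybenzyl alcohol
Product: 10 [4-(methoxymethoxy)phenyl]methanol
Conditions: K2CO3 (1.5 equiv), MOMCl (1.1 equiv), acetone, 0 → 23 °C
Reagents that add atoms: chloromethyl methyl ether (MOMCl), COCCl
Why: In this chemoselective Williamson-type alkylation carbonate ionises only the phenol, so the benzylic alcohol stays free.

Step 7
Reactants: 10 [4-(methoxymethoxy)phenyl]methanol; 11 geranyl bromide
Product: 13 {3-[(2E)-3,7-dimethylocta-2,6-dien-1-yl]-4-(methoxymethoxy)phenyl}methanol, via dilithiated benzyl alkoxide 12 (not isolated)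
Conditions: n-BuLi (2.2 equiv), TMEDA, THF, 0 °C; CuBr·SMe2 (10 mol %), −40 °C; 11, −40 → 0 °C; H2O
Reagents that add atoms: n-butyllithium, [Li]CCCC (lithium of 12 only)
Why: Directed ortho-metalation next to the strongly directing OMOM group, followed by copper-catalysed SN2 allylation, puts the geranyl chain at C3' without allylic transposition and keeps the E alkene of 11.

Step 8
Reactants: 13 {3-[(2E)-3,7-dimethylocta-2,6-dien-1-yl]-4-(methoxymethoxy)phenyl}methanol
Product: 14 4-(bromomethyl)-2-[(2E)-3,7-dimethylocta-2,6-dien-1-yl]-1-(methoxymethoxy)benzene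
Conditions: CBr4, PPh3, CH2Cl2, 0 °C
Reagents that add atoms: carbon tetrabromide, BrC(Br)(Br)Br
Why: The Appel reaction turns the benzylic alcohol into the bromide under neutral conditions, so neither the MOM ether nor the trisubstituted alkenes meet HBr.

Step 9
Reactants: 15 (2S,5S)-hexane-2,5-diol
Product: 16 (2S,5S)-hexane-2,5-diyl dimethanesulfonate
Conditions: MsCl (2.4 equiv), Et3N, CH2Cl2, 0 °C
Reagents that add atoms: methanesulfonyl chloride, CS(=O)(=O)Cl
Why: O-Sulfonylation activates both secondary alcohols without breaking a C–O bond, so both stereocentres are retained.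

Step 10
Reactants: 16 (2S,5S)-hexane-2,5-diyl dimethanesulfonate
Product: 17 (2R,5R)-2,5-dimethylthiolane
Conditions: Na2S·9H2O, EtOH, 23 °C
Reagents that add atoms: sodium sulfide, [Na+].[Na+].[S-2]
Why: A double SN2 displacement (intermolecular, then 5-exo-tet) inverts both centres cleanly and turns (2S,5S) into the C2-symmetric (2R,5R)-sulfide.

Step 11
Reactants: 14 4-(bromomethyl)-2-[(2E)-3,7-dimethylocta-2,6-dien-1-yl]-1-(methoxymethoxy)benzene; 17 (2R,5R)-2,5-dimethylthiolane
Product: 18 (2R,5R)-1-{[3-geranyl-4-(methoxymethoxy)phenyl]methyl}-2,5-dimethylthiolan-1-ium tetrafluoroborate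
Conditions: AgBF4, CH2Cl2, 0 °C, dark
Reagents that add atoms: silver tetrafluoroborate, [Ag+].F[B-](F)(F)F
Why: S-Alkylation is driven by precipitation of AgBr, and because both lone pairs of the C2-symmetric sulfide are equivalent a single salt forms in which sulfur is no stereocentre.

Step 12
Reactants: 8 2-hydroxy-4,6-bis(methoxymethoxy)-5-methyl-1-benzofuran-3(2H)-one; 18 (2R,5R)-1-{[3-geranyl-4-(methoxymethoxy)phenyl]methyl}-2,5-dimethylthiolan-1-ium tetrafluoroborate
Product: 22 (2R,3R)-2-[3-geranyl-4-(methoxymethoxy)phenyl]-3-hydroxy-5,7-bis(methoxymethoxy)-6-methyl-2,3-dihydro-4H-chromen-4-one, via sulfonium benzylide 19 (not isolated), via open-chain ketoaldehyde 20 (not isolated), via trans-epoxy ketone 21 (not isolated)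
Conditions: 18, KN(SiMe3)2 (1.0 equiv), THF, −78 °C; 8, NaH (1.0 equiv), THF, 0 °C; combine at −78 °C; then AcOH (3 equiv), −78 → 23 °C
Reagents that add atoms: none
Why: NaH opens lactol 8 to the phenolate of ketoaldehyde 20, in which the doubly ortho-substituted, phenolate-conjugated ketone is inert so that benzylide 19 adds only to the CHO group; the anti betaine collapses by 3-exo-tet displacement of the thiolane (inversion at the ylide carbon) to trans-epoxy ketone 21. After the cold AcOH quench the freed O1 opens the epoxide at the benzylic carbon in a 6-endo-tet closure (second inversion), so that the ArCH unit ends up inserted between O1 and the former lactol carbon and the five-membered ring has grown into ring C. The closest known reaction types are the asymmetric sulfur-ylide (Corey–Chaykovsky type) epoxidation of aldehydes with C2-symmetric thiolanes, the ylide homologation of sugar lactols and the cyclisation of 2'-hydroxychalcone epoxides to dihydroflavonols. C2 is controlled by the auxiliary: the methyl group of the (2R,5R)-thiolane that is cis to the ylide carbon shields one face, which should give the (S)-epoxide carbon and, after the second inversion, (2R). C3 is controlled by the anti-betaine (trans-epoxide) preference of semistabilised ylides and becomes (3R), its C–O bond never being broken afterwards. The selectivity needed is 6-endo over 5-exo opening, and it is secured by the para-MOM-oxy group of ring B, which loosens the benzylic C–O bond, by closing under mild acid instead of as the phenolate, and by the diequatorial 2,3-trans product being the more stable one.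

Step 13
Reactants: 22 (2R,3R)-2-[3-geranyl-4-(methoxymethoxy)phenyl]-3-hydroxy-5,7-bis(methoxymethoxy)-6-methyl-2,3-dihydro-4H-chromen-4-one
Product: 23 (2R,3R)-2-{3-[(2E)-3,7-dimethylocta-2,6-dien-1-yl]-4-hydroxyphenyl}-3,5,7-trihydroxy-6-methyl-2,3-dihydro-4H-chromen-4-one
Conditions: 3 M aq HCl, MeOH, 45 °C
Reagents that add atoms: none
Why: Acid-catalysed transacetalisation to methanol removes the three aryl MOM ethers, C3 is not enolised under these conditions, 2,3-trans is the thermodynamic arrangement, and the trisubstituted alkenes should tolerate this acidity.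

Compound list
1 | 2-methylresorcinol | Cc1c(O)cccc1O | starting material
2 | 1,3-bis(methoxymethoxy)-2-methylbenzene | Cc1c(OCOC)cccc1OCOC | intermediate
3 | 2-[3,5-bis(methoxymethoxy)-4-methylphenyl]-4,4,5,5-tetramethyl-1,3,2-dioxaborolane | Cc1c(OCOC)cc(B2OC(C)(C)C(C)(C)O2)cc1OCOC | intermediate
4 | 3,5-bis(methoxymethoxy)-4-methylphenol | Cc1c(OCOC)cc(O)cc1OCOC | intermediate
5 | 2-bromo-3,5-bis(methoxymethoxy)-4-methylphenol | Cc1c(OCOC)cc(O)c(Br)c1OCOC | intermediate
6 | lithium 2-lithio-3,5-bis(methoxymethoxy)-4-methylphenolate | Cc1c(OCOC)cc(O[Li])c([Li])c1OCOC | intermediate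
7 | 1-[6-hydroxy-2,4-bis(methoxymethoxy)-3-methylphenyl]ethan-1-one | CC(=O)c1c(O)cc(OCOC)c(C)c1OCOC | intermediate
8 | 2-hydroxy-4,6-bis(methoxymethoxy)-5-methyl-1-benzofuran-3(2H)-one (lactol, C2 epimers interconvert) | OC1Oc2cc(OCOC)c(C)c(OCOC)c2C1=O | intermediate
9 | 4-hydroxybenzyl alcohol | OCc1ccc(O)cc1 | starting material
10 | [4-(methoxymethoxy)phenyl]methanol | COCOc1ccc(CO)cc1 | intermediate
11 | geranyl bromide, (2E)-1-bromo-3,7-dimethylocta-2,6-diene | CC(C)=CCC/C(C)=C/CBr | starting material
12 | lithium [3-lithio-4-(methoxymethoxy)phenyl]methanolate | COCOc1ccc(CO[Li])cc1[Li] | intermediate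
13 | {3-[(2E)-3,7-dimethylocta-2,6-dien-1-yl]-4-(methoxymethoxy)phenyl}methanol | CC(C)=CCC/C(C)=C/Cc1cc(CO)ccc1OCOC | intermediate
14 | 4-(bromomethyl)-2-[(2E)-3,7-dimethylocta-2,6-dien-1-yl]-1-(methoxymethoxy)benzene | CC(C)=CCC/C(C)=C/Cc1cc(CBr)ccc1OCOC | intermediate
15 | (2S,5S)-hexane-2,5-diol | C[C@H](O)CC[C@H](C)O | starting material
16 | (2S,5S)-hexane-2,5-diyl dimethanesulfonate | C[C@H](OS(C)(=O)=O)CC[C@H](C)OS(C)(=O)=O | intermediate
17 | (2R,5R)-2,5-dimethylthiolane | C[C@@H]1CC[C@@H](C)S1 | intermediate
18 | (2R,5R)-1-{[3-geranyl-4-(methoxymethoxy)phenyl]methyl}-2,5-dimethylthiolan-1-ium tetrafluoroborate | CC(C)=CCC/C(C)=C/Cc1cc(C[S+]2[C@H](C)CC[C@H]2C)ccc1OCOC.F[B-](F)(F)F | intermediate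
19 | sulfonium benzylide derived from 18 | CC(C)=CCC/C(C)=C/Cc1cc([CH-][S+]2[C@H](C)CC[C@H]2C)ccc1OCOC | intermediate
20 | 2-[6-hydroxy-2,4-bis(methoxymethoxy)-3-methylphenyl]-2-oxoacetaldehyde, open-chain tautomer of 8 (present as its sodium phenolate) | O=CC(=O)c1c(O)cc(OCOC)c(C)c1OCOC | intermediate
21 | {(2R,3S)-3-[3-geranyl-4-(methoxymethoxy)phenyl]oxiran-2-yl}[6-hydroxy-2,4-bis(methoxymethoxy)-3-methylphenyl]methanone | CC(C)=CCC/C(C)=C/Cc1cc([C@@H]2O[C@H]2C(=O)c2c(O)cc(OCOC)c(C)c2OCOC)ccc1OCOC | intermediate
22 | (2R,3R)-2-[3-geranyl-4-(methoxymethoxy)phenyl]-3-hydroxy-5,7-bis(methoxymethoxy)-6-methyl-2,3-dihydro-4H-chromen-4-one | CC(C)=CCC/C(C)=C/Cc1cc([C@H]2Oc3cc(OCOC)c(C)c(OCOC)c3C(=O)[C@@H]2O)ccc1OCOC | intermediate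
23 | (2R,3R)-2-{3-[(2E)-3,7-dimethylocta-2,6-dien-1-yl]-4-hydroxyphenyl}-3,5,7-trihydroxy-6-methyl-2,3-dihydro-4H-chromen-4-one | CC(C)=CCC/C(C)=C/Cc1cc([C@H]2Oc3cc(O)c(C)c(O)c3C(=O)[C@@H]2O)ccc1O | target

Total step count: 13. Longest linear sequence: 7 (steps 1–5, 12, 13).

Steps most likely to fail

Step 12. O1 may attack the α-carbon (5-exo), followed by loss of water. Leakage through the syn betaine would lower the enantiomeric purity if the closure turns SN1-like. A 1,2-aroyl shift of the acid-activated epoxide and hydride transfer between ketoaldehyde molecules before the ylide arrives are further risks. The fallback sets out from 8 and 14 and comes back at 23. Bromide 14 is quaternised with PPh3 to the benzyltriphenylphosphonium bromide F1. Wittig chain extension of lactol 8 (two equivalents of KN(SiMe3)2, then iodine-catalysed E/Z equilibration) gives the (E)-2'-hydroxychalcone F2. The phenol is capped with MOMCl to give the tetra-MOM chalcone F3. Juliá–Colonna epoxidation (poly-L-leucine, urea–H2O2, DBU, THF) is nucleophilic and leaves the geranyl alkenes alone, and it gives the (αR,βS)-epoxychalcone F4. Methanolic HCl then removes all four MOM groups and closes ring C by the established epoxychalcone-to-dihydroflavonol cyclisation, which leads directly to 23.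

Step 5. The aldehyde may be over-oxidised to the acid level, and the hot selenous acid medium may cleave the MOM group ortho to the ketone. The fallback sets out from 7 and comes back at 8. LiN(SiMe3)2/Me3SiCl converts 7 into the bis-silylated enol ether F5. Rubottom oxidation (mCPBA, NaHCO3, CH2Cl2, then mild aqueous work-up) gives the α-hydroxy ketone F6. Cu(OAc)2 in MeOH at 23 °C oxidises the ketol to the ketoaldehyde, which closes to lactol 8.

Step 13. The acid may cyclise the geranyl chain onto the liberated 4'-hydroxyl, and reversible opening of ring C may partly epimerise C2 once that phenol is free. The fallback sets out from 22 and comes back at 23. Instead of Brønsted-acid solvolysis, a buffered silyl transfer (Me3SiOTf, 2,2'-bipyridyl, MeCN, 0 °C) exchanges the aryl MOM ethers for silyl ethers and silylates the C3 hydroxyl, which gives the tetrakis(trimethylsilyl) ether F7. Water at neutral pH then hydrolyses F7 to 23 without the geranyl phenol ever meeting a protic acid.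

Further compounds
F1 | step 12 | {[3-geranyl-4-(methoxymethoxy)phenyl]methyl}triphenylphosphonium bromide | CC(C)=CCC/C(C)=C/Cc1cc(C[P+](c2ccccc2)(c2ccccc2)c2ccccc2)ccc1OCOC.[Br-]
F2 | step 12 | (E)-3-[3-geranyl-4-(methoxymethoxy)phenyl]-1-[6-hydroxy-2,4-bis(methoxymethoxy)-3-methylphenyl]prop-2-en-1-one | CC(C)=CCC/C(C)=C/Cc1cc(/C=C/C(=O)c2c(O)cc(OCOC)c(C)c2OCOC)ccc1OCOC
F3 | step 12 | (E)-3-[3-geranyl-4-(methoxymethoxy)phenyl]-1-[2,4,6-tris(methoxymethoxy)-3-methylphenyl]prop-2-en-1-one | CC(C)=CCC/C(C)=C/Cc1cc(/C=C/C(=O)c2c(OCOC)cc(OCOC)c(C)c2OCOC)ccc1OCOC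
F4 | step 12 | {(2R,3S)-3-[3-geranyl-4-(methoxymethoxy)phenyl]oxiran-2-yl}[2,4,6-tris(methoxymethoxy)-3-methylphenyl]methanone | CC(C)=CCC/C(C)=C/Cc1cc([C@@H]2O[C@H]2C(=O)c2c(OCOC)cc(OCOC)c(C)c2OCOC)ccc1OCOC
F5 | step 5 | {1-[2,4-bis(methoxymethoxy)-3-methyl-6-(trimethylsilyloxy)phenyl]ethenyloxy}trimethylsilane | C=C(O[Si](C)(C)C)c1c(O[Si](C)(C)C)cc(OCOC)c(C)c1OCOC
F6 | step 5 | 2-hydroxy-1-[6-hydroxy-2,4-bis(methoxymethoxy)-3-methylphenyl]ethan-1-one | OCC(=O)c1c(O)cc(OCOC)c(C)c1OCOC
F7 | step 13 | (2R,3R)-2-[3-geranyl-4-(trimethylsilyloxy)phenyl]-6-methyl-3,5,7-tris(trimethylsilyloxy)-2,3-dihydro-4H-chromen-4-one | CC(C)=CCC/C(C)=C/Cc1cc([C@H]2Oc3cc(O[Si](C)(C)C)c(C)c(O[Si](C)(C)C)c3C(=O)[C@@H]2O[Si](C)(C)C)ccc1O[Si](C)(C)C
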